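**Retrosynthetic overview**
1. The route rests on one feature of the ten-membered carbocycle (C1–C10): the C9 carbinol is allylic to the E-trisubstituted C1=C10 alkene (C14 methyl on C10). This is the retron of a syn hydro-alkylation of a C1≡C10 methyl alkyne by a C9 aldehyde, so the ring is cut at C9–C10 (Ni(0)/carbene/silane reductive ynal macrocyclisation).
2. Ring order: γ-lactone (O–C8/C12, trans at C7–C8) first, ten-membered carbocycle second, 4,5-oxirane last. The C11=C13 methylene is added after ring closure so that no enoate competes at nickel.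
3. Ynal precursor: Evans syn-aldol of a succinate imide with a Z-enynal (sets C6, C7), then Felkin-controlled dithiane addition to the C8 aldehyde with in-flask lactonisation (sets C8) and unmasking of C9.
4. Z-enynal: Negishi coupling of a homopropargyl zinc reagent with a (Z)-β-iodo-enoate, then reduction and oxidation.
5. Endgame: α-methylenation, C9 silyl ether → isobutyrate, C6 desilylation, hydroxyl-directed epoxidation of C4=C5.

Key step: step 13

Remark: germacrane numbering is used for all intermediates (ring C1–C10; C11, C12, C13 on C7; C14 on C10; C15 on C4). Every compound marked "starting material" in the list is assumed to be purchasable.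

**Step 1**
Reactants: 1 pent-3-yn-1-ol
Product: 2 5-iodopent-2-yne
Conditions: I2, PPh3, imidazole, CH2Cl2, 0 °C → rt
Reagents that add atoms: iodine, II
Why: Appel iodination of a primary alcohol goes by SN2 displacement of the oxyphosphonium ion and leaves the internal alkyne untouched.

**Step 2**
Reactants: 3 ethyl but-2-ynoate
Product: 4 ethyl (Z)-3-iodobut-2-enoate
Conditions: NaI, AcOH, 110 °C
Reagents that add atoms: sodium iodide, [Na+].[I-]
Why: Conjugate hydroiodination of an ynoate, in which iodide adds at C3 and protonation occurs anti, so iodine and ester should end cis (Z).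

**Step 3**
Reactants: 2 5-iodopent-2-yne; 4 ethyl (Z)-3-iodobut-2-enoate
Product: 6 ethyl (Z)-3-methyloct-2-en-6-ynoate, via pent-3-yn-1-ylzinc iodide 5 (not isolated)
Conditions: Zn dust (activated), LiCl, THF, 40 °C; then 4, Pd(PPh3)4 (3 mol%), THF, rt
Reagents that add atoms: none
Why: Negishi sp3–sp2 coupling, in which oxidative addition and reductive elimination at the alkenyl iodide proceed with retention, so the new chain lands cis to the ester and the Z geometry of the future C4=C5 alkene is fixed.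

**Step 4**
Reactants: 6 ethyl (Z)-3-methyloct-2-en-6-ynoate
Product: 7 (Z)-3-methyloct-2-en-6-yn-1-ol
Conditions: DIBAL-H (2.2 equiv), CH2Cl2, −78 °C; Rochelle salt
Reagents that add atoms: none
Why: 1,2-Reduction of an enoate by DIBAL-H gives the allylic alcohol without touching the alkene geometry or the alkyne.

**Step 5**
Reactants: 7 (Z)-3-methyloct-2-en-6-yn-1-ol
Product: 8 (Z)-3-methyloct-2-en-6-ynal
Conditions: TEMPO (10 mol%), PhI(OAc)2 (1.1 equiv), CH2Cl2, rt
Reagents that add atoms: none
Why: Oxoammonium (TEMPO) oxidation of a primary allylic alcohol runs under nearly neutral conditions that leave Z-allylic alcohols of the nerol type unisomerised.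

**Step 6**
Reactants: 9 4-tert-butoxy-4-oxobutanoic acid; 10 (S)-4-benzyloxazolidin-2-one
Product: 12 tert-butyl 4-[(4S)-4-benzyl-2-oxo-1,3-oxazolidin-3-yl]-4-oxobutanoate, via mixed pivalic anhydride 11 (not isolated)
Conditions: PivCl, Et3N, THF, −20 °C; then 10, LiCl, −20 °C → rt
Reagents that add atoms: none
Why: N-Acylation of the oxazolidinone by a mixed anhydride under LiCl/Et3N activation, with attack at the less hindered succinyl carbonyl.

**Step 7**
Reactants: 12 tert-butyl 4-[(4S)-4-benzyl-2-oxo-1,3-oxazolidin-3-yl]-4-oxobutanoate; 8 (Z)-3-methyloct-2-en-6-ynal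
Product: 14 tert-butyl (3S,4R,5Z)-3-{[(4S)-4-benzyl-2-oxo-1,3-oxazolidin-3-yl]carbonyl}-4-hydroxy-6-methylundec-5-en-9-ynoate, via dibutylboron Z-enolate 13 (not isolated)
Conditions: n-Bu2BOTf, i-Pr2NEt, CH2Cl2, −78 → 0 °C; then 8, −78 → 0 °C; pH 7 buffer, MeOH, H2O2, 0 °C
Reagents that add atoms: none
Why: Evans syn-aldol, in which the Z-boron enolate reacts through a closed chair transition state on the face away from the benzyl group and so sets C7 and C6 (O6 syn to the C11 arm), while the tert-butyl ester keeps the new C6 hydroxyl from lactonising onto C12.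

**Step 8**
Reactants: 14 aldol adduct
Product: 15 tert-butyl (3S,4R,5Z)-3-{[(4S)-4-benzyl-2-oxo-1,3-oxazolidin-3-yl]carbonyl}-4-[(tert-butyldimethylsilyl)oxy]-6-methylundec-5-en-9-ynoate
Conditions: TBSOTf, 2,6-lutidine, CH2Cl2, −78 °C
Reagents that add atoms: tert-butyldimethylsilyl triflate, CC(C)(C)[Si](C)(C)OS(=O)(=O)C(F)(F)F
Why: Silylation of the secondary alcohol with a silyl triflate under buffered cold conditions avoids retro-aldol and allylic ionisation and blocks O6 until the last stage.

**Step 9**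
Reactants: 15 silyl ether imide
Product: 16 tert-butyl (3R,4R,5Z)-4-[(tert-butyldimethylsilyl)oxy]-3-(hydroxymethyl)-6-methylundec-5-en-9-ynoate
Conditions: LiBH4, MeOH (1.1 equiv), THF, 0 °C
Reagents that add atoms: none
Why: Reductive cleavage of the N-acyl oxazolidinone by LiBH4 occurs at the activated exocyclic imide carbonyl and spares the hindered tert-butyl ester, giving C8 as a primary alcohol and releasing the auxiliary.

**Step 10**
Reactants: 16 primary alcohol
Product: 17 tert-butyl (3S,4R,5Z)-4-[(tert-butyldimethylsilyl)oxy]-3-formyl-6-methylundec-5-en-9-ynoate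
Conditions: Dess–Martin periodinane, NaHCO3, CH2Cl2, 0 °C → rt; used crude
Reagents that add atoms: none
Why: Dess–Martin oxidation under buffered, non-basic conditions should give the α-branched aldehyde without epimerisation at C7 or β-elimination of the silyloxy group.

**Step 11**
Reactants: 17 C8 aldehyde; 18 1,3-dithiane
Product: 21 (4R,5R)-4-{(1R,2Z)-1-[(tert-butyldimethylsilyl)oxy]-3-methyloct-2-en-6-yn-1-yl}-5-(1,3-dithian-2-yl)oxolan-2-one, via 2-lithio-1,3-dithiane 19 (not isolated), via lithium C8-alkoxide 20 (not isolated)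
Conditions: 18, n-BuLi (1.05 equiv), THF, −30 °C; then 17, −78 °C; then t-BuOK (0.2 equiv), −78 → 0 °C; aq NH4Cl
Reagents that add atoms: none
Why: Corey–Seebach acyl-anion addition in the Felkin–Anh sense (attack anti to the large C6 branch on C7, past H7) should set C8 with O8 syn to the C11 arm, and the alkoxide then closes onto the tert-butyl ester (5-exo-trig transesterification) to give the trans-γ-lactone.

**Step 12**
Reactants: 21 dithianyl lactone
Product: 22 (2R,3R)-3-{(1R,2Z)-1-[(tert-butyldimethylsilyl)oxy]-3-methyloct-2-en-6-yn-1-yl}-5-oxooxolane-2-carbaldehyde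
Conditions: MeI (excess), CaCO3, MeCN/H2O (9:1), 40 °C; dried azeotropically and used at once
Reagents that add atoms: water, O
Why: Alkylative hydrolysis of the dithiane (S-methylation, ring opening to the thionium ion, capture by water) runs under buffered neutral conditions that should spare the allylic silyl ether, the alkyne and the C8 centre of the α-acyloxy aldehyde.

**Step 13**
Reactants: 22 trans-lactone ynal
Product: 23 (1(10)E,4Z,6R,7R,8R,9S)-6-[(tert-butyldimethylsilyl)oxy]-9-[(triethylsilyl)oxy]-13-norgermacra-1(10),4-dien-12,8-olide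
Conditions: Ni(cod)2 (30 mol%), IMes·HCl (30 mol%), t-BuOK (28 mol%), Et3SiH (5 equiv), THF, 45 °C; 22 added over 8 h by syringe pump (final 0.003 M)
Reagents that add atoms: triethylsilane, CC[SiH](CC)CC
Why: Ni(0)–IMes binds the C1≡C10 alkyne and the C9 aldehyde and couples them oxidatively to an oxanickelacyclopentene (C9–C10 bond, Ni–C1, Ni–O9); σ-bond metathesis with Et3SiH turns Ni–O9 into the O9–SiEt3 ether and a vinyl nickel hydride, and C1–H reductive elimination with retention completes a syn addition, so C2 and C9 end trans and the C1=C10 alkene is E by mechanism. The closest known reaction type is the nickel/N-heterocyclic carbene/silane reductive macrocyclisation of ynals to cyclic allylic silyl ethers. The ten-membered carbocycle (C1–C10) closes in the endocyclic mode (10-endo-dig, C–C bond at the distal methyl-bearing alkyne carbon C10, both alkyne carbons inside the ring). The new stereocentre C9 is controlled by C8: in the polar Felkin–Anh arrangement the C8–O(lactone) bond lies anti to the incoming C10, which passes H8 rather than C7, and this should give the 8,9-anti (9S) silyl ether. The step needs endo over exo regioselectivity and ring closure over oligomerisation: the compact IMes ligand lets aldehyde–alkyne sterics decide, so the bond forms at the small methyl terminus C10 and not at the tethered C1 (a bulky carbene would push towards the nine-membered exocyclic mode), and the Z C4=C5 alkene and the trans-lactone hold the chain ends close under slow-addition dilution. No competing π-acceptor is present, because the C11=C13 enoate is installed only afterwards.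

**Step 14**
Reactants: 23 macrocyclic lactone
Product: 26 (1(10)E,4Z,6R,7R,8R,9S)-6-[(tert-butyldimethylsilyl)oxy]-9-[(triethylsilyl)oxy]germacra-1(10),4,11(13)-trien-12,8-olide, via Mannich base 24 (not isolated), via trimethylammonium iodide 25 (not isolated)
Conditions: LDA, THF, −78 °C; Me2N=CH2+ I−, −78 → 0 °C; then MeI (excess), MeOH, rt; then DBU, CH2Cl2, rt
Reagents that add atoms: N,N-dimethylmethyleneiminium iodide, C=[N+](C)C.[I-]
Why: Eschenmoser methylenation (Mannich reaction of the lactone lithium enolate at C11, N-quaternisation, E1cB loss of trimethylamine) installs the C11=C13 exo-methylene, and no stereocentre is at risk because C7 is not enolisable.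

**Step 15**
Reactants: 26 bis-silyl methylene lactone
Product: 27 (1(10)E,4Z,6R,7R,8R,9S)-6-[(tert-butyldimethylsilyl)oxy]-9-hydroxygermacra-1(10),4,11(13)-trien-12,8-olide
Conditions: HF·pyridine, pyridine, THF, 0 °C
Reagents that add atoms: none
Why: Fluoride-mediated desilylation is much faster for the triethylsilyl than for the tert-butyldimethylsilyl ether, so O9 should be freed selectively under buffered conditions that do not ionise the allylic C–O bonds.

**Step 16**
Reactants: 27 C9 alcohol
Product: 28 (1(10)E,4Z,6R,7R,8R,9S)-6-[(tert-butyldimethylsilyl)oxy]-9-(2-methylpropanoyloxy)germacra-1(10),4,11(13)-trien-12,8-olide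
Conditions: (i-PrCO)2O, DMAP, Et3N, CH2Cl2, 0 °C → rt
Reagents that add atoms: isobutyric anhydride, CC(C)C(=O)OC(=O)C(C)C
Why: DMAP-catalysed acylation of the secondary allylic alcohol takes place at oxygen, so C9 keeps its configuration.

**Step 17**
Reactants: 28 C9 isobutyrate
Product: 29 (1(10)E,4Z,6R,7S,8R,9S)-6-hydroxy-9-(2-methylpropanoyloxy)germacra-1(10),4,11(13)-trien-12,8-olide
Conditions: HF·pyridine, pyridine, THF, 0 °C → rt
Reagents that add atoms: none
Why: Buffered fluoride cleavage of the TBS ether avoids base (no translactonisation to O6, no acyl migration) and strong acid (no allylic ionisation or transannular cyclisation).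

**Step 18**
Reactants: 29 C6 allylic alcohol
Product: 30 (1(10)E,4S,5R,6S,7S,8R,9S)-4,5-epoxy-6-hydroxy-9-(2-methylpropanoyloxy)germacra-1(10),11(13)-dien-12,8-olide (target)
Conditions: VO(acac)2 (5 mol%), t-BuOOH (1.5 equiv), CH2Cl2, 0 °C
Reagents that add atoms: tert-butyl hydroperoxide, CC(C)(C)OO
Why: Vanadium-catalysed hydroxyl-directed epoxidation, in which the C6 vanadate delivers oxygen only to the allylic C4=C5 alkene and, with H6 eclipsing the alkene plane (A1,3 strain from the cis C3 substituent), on the outer face syn to O6, which should give the threo (4S,5R) cis-epoxide and leave C1=C10 and C11=C13 alone.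

**Compound list**
1 | pent-3-yn-1-ol | CC#CCCO | starting material
2 | 5-iodopent-2-yne | CC#CCCI | intermediate
3 | ethyl but-2-ynoate | CCOC(=O)C#CC | starting material
4 | ethyl (Z)-3-iodobut-2-enoate | CCOC(=O)/C=C(C)\I | intermediate
5 | pent-3-yn-1-ylzinc iodide (not isolated) | CC#CCC[Zn]I | intermediate
6 | ethyl (Z)-3-methyloct-2-en-6-ynoate | CCOC(=O)/C=C(C)\CCC#CC | intermediate
7 | (Z)-3-methyloct-2-en-6-yn-1-ol | OC/C=C(C)\CCC#CC | intermediate
8 | (Z)-3-methyloct-2-en-6-ynal | O=C/C=C(C)\CCC#CC | intermediate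
9 | 4-tert-butoxy-4-oxobutanoic acid | CC(C)(C)OC(=O)CCC(=O)O | starting material
10 | (S)-4-benzyloxazolidin-2-one | O=C1OC[C@H](Cc2ccccc2)N1 | starting material
11 | 4-tert-butoxy-4-oxobutanoic pivalic anhydride (not isolated) | CC(C)(C)C(=O)OC(=O)CCC(=O)OC(C)(C)C | intermediate
12 | tert-butyl 4-[(4S)-4-benzyl-2-oxo-1,3-oxazolidin-3-yl]-4-oxobutanoate | O=C1OC[C@H](Cc2ccccc2)N1C(=O)CCC(=O)OC(C)(C)C | intermediate
13 | dibutylboron Z-enolate of 12 (not isolated) | CCCCB(CCCC)O/C(=C\CC(=O)OC(C)(C)C)N1C(=O)OC[C@@H]1Cc2ccccc2 | intermediate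
14 | tert-butyl (3S,4R,5Z)-3-{[(4S)-4-benzyl-2-oxo-1,3-oxazolidin-3-yl]carbonyl}-4-hydroxy-6-methylundec-5-en-9-ynoate | O=C1OC[C@H](Cc2ccccc2)N1C(=O)[C@@H](CC(=O)OC(C)(C)C)[C@H](O)/C=C(C)\CCC#CC | intermediate
15 | tert-butyl (3S,4R,5Z)-3-{[(4S)-4-benzyl-2-oxo-1,3-oxazolidin-3-yl]carbonyl}-4-[(tert-butyldimethylsilyl)oxy]-6-methylundec-5-en-9-ynoate | O=C1OC[C@H](Cc2ccccc2)N1C(=O)[C@@H](CC(=O)OC(C)(C)C)[C@H](O[Si](C)(C)C(C)(C)C)/C=C(C)\CCC#CC | intermediate
16 | tert-butyl (3R,4R,5Z)-4-[(tert-butyldimethylsilyl)oxy]-3-(hydroxymethyl)-6-methylundec-5-en-9-ynoate | OC[C@@H](CC(=O)OC(C)(C)C)[C@H](O[Si](C)(C)C(C)(C)C)/C=C(C)\CCC#CC | intermediate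
17 | tert-butyl (3S,4R,5Z)-4-[(tert-butyldimethylsilyl)oxy]-3-formyl-6-methylundec-5-en-9-ynoate | O=C[C@@H](CC(=O)OC(C)(C)C)[C@H](O[Si](C)(C)C(C)(C)C)/C=C(C)\CCC#CC | intermediate
18 | 1,3-dithiane | C1CSCSC1 | starting material
19 | 2-lithio-1,3-dithiane (not isolated) | [Li]C1SCCCS1 | intermediate
20 | lithium alkoxide of tert-butyl (3R,4R,5Z)-4-[(tert-butyldimethylsilyl)oxy]-3-[(R)-(1,3-dithian-2-yl)(hydroxy)methyl]-6-methylundec-5-en-9-ynoate (not isolated) | [Li+].[O-][C@@H](C1SCCCS1)[C@@H](CC(=O)OC(C)(C)C)[C@H](O[Si](C)(C)C(C)(C)C)/C=C(C)\CCC#CC | intermediate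
21 | (4R,5R)-4-{(1R,2Z)-1-[(tert-butyldimethylsilyl)oxy]-3-methyloct-2-en-6-yn-1-yl}-5-(1,3-dithian-2-yl)oxolan-2-one | S1CCCSC1[C@@H]2OC(=O)C[C@H]2[C@H](O[Si](C)(C)C(C)(C)C)/C=C(C)\CCC#CC | intermediate
22 | (2R,3R)-3-{(1R,2Z)-1-[(tert-butyldimethylsilyl)oxy]-3-methyloct-2-en-6-yn-1-yl}-5-oxooxolane-2-carbaldehyde | O=C[C@@H]1OC(=O)C[C@H]1[C@H](O[Si](C)(C)C(C)(C)C)/C=C(C)\CCC#CC | intermediate
23 | (1(10)E,4Z,6R,7R,8R,9S)-6-[(tert-butyldimethylsilyl)oxy]-9-[(triethylsilyl)oxy]-13-norgermacra-1(10),4-dien-12,8-olide | C1C(=O)O[C@@H]2[C@@H]1[C@H](O[Si](C)(C)C(C)(C)C)/C=C(C)\CC/C=C(\C)[C@@H]2O[Si](CC)(CC)CC | intermediate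
24 | C11-(dimethylaminomethyl) derivative of 23, C11 epimers (not isolated) | CN(C)CC1C(=O)O[C@@H]2[C@@H]1[C@H](O[Si](C)(C)C(C)(C)C)/C=C(C)\CC/C=C(\C)[C@@H]2O[Si](CC)(CC)CC | intermediate
25 | C11-(trimethylammoniomethyl) iodide of 23 (not isolated) | C[N+](C)(C)CC1C(=O)O[C@@H]2[C@@H]1[C@H](O[Si](C)(C)C(C)(C)C)/C=C(C)\CC/C=C(\C)[C@@H]2O[Si](CC)(CC)CC.[I-] | intermediate
26 | (1(10)E,4Z,6R,7R,8R,9S)-6-[(tert-butyldimethylsilyl)oxy]-9-[(triethylsilyl)oxy]germacra-1(10),4,11(13)-trien-12,8-olide | C=C1C(=O)O[C@@H]2[C@@H]1[C@H](O[Si](C)(C)C(C)(C)C)/C=C(C)\CC/C=C(\C)[C@@H]2O[Si](CC)(CC)CC | intermediate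
27 | (1(10)E,4Z,6R,7R,8R,9S)-6-[(tert-butyldimethylsilyl)oxy]-9-hydroxygermacra-1(10),4,11(13)-trien-12,8-olide | C=C1C(=O)O[C@@H]2[C@@H]1[C@H](O[Si](C)(C)C(C)(C)C)/C=C(C)\CC/C=C(\C)[C@@H]2O | intermediate
28 | (1(10)E,4Z,6R,7R,8R,9S)-6-[(tert-butyldimethylsilyl)oxy]-9-(2-methylpropanoyloxy)germacra-1(10),4,11(13)-trien-12,8-olide | C=C1C(=O)O[C@@H]2[C@@H]1[C@H](O[Si](C)(C)C(C)(C)C)/C=C(C)\CC/C=C(\C)[C@@H]2OC(=O)C(C)C | intermediate
29 | (1(10)E,4Z,6R,7S,8R,9S)-6-hydroxy-9-(2-methylpropanoyloxy)germacra-1(10),4,11(13)-trien-12,8-olide | C=C1C(=O)O[C@@H]2[C@@H]1[C@H](O)/C=C(C)\CC/C=C(\C)[C@@H]2OC(=O)C(C)C | intermediate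
30 | (1(10)E,4S,5R,6S,7S,8R,9S)-4,5-epoxy-6-hydroxy-9-(2-methylpropanoyloxy)germacra-1(10),11(13)-dien-12,8-olide | C=C1C(=O)O[C@@H]2[C@@H]1[C@H](O)[C@H]1O[C@@]1(C)CC/C=C(\C)[C@@H]2OC(=O)C(C)C | target

**Step count**
Total: 18 steps. Longest linear sequence: 16 steps (from 3: steps 2–5 and 7–18).

**Steps most likely to fail**

Step 13 (key macrocyclisation). The strained transition state leading to the ten-membered E-cycloalkene may lose to intermolecular coupling, to closure at C1 (nine-membered ring with an exocyclic ethylidene) or to plain hydrosilylation of the aldehyde. The facial bias at C9 may also be eroded by the ring constraint. The fallback forms the same C9–C10 bond with chromium instead of nickel. It sets out from 16. Hydrozirconation of the methyl alkyne with Cp2Zr(H)Cl (excess, THF, rt, equilibration towards Zr on the methyl-bearing carbon) and iodinolysis should give tert-butyl (3R,4R,5Z,9E)-4-[(tert-butyldimethylsilyl)oxy]-3-(hydroxymethyl)-10-iodo-6-methylundeca-5,9-dienoate F1. Buffered Dess–Martin oxidation gives the corresponding 3-formyl ester F2. Lithiodithiane addition and lactonisation as in step 11 give the iodo-dienyl dithianyl lactone F3, and MeI/CaCO3 hydrolysis gives the iodo-dienyl lactone aldehyde F4. Nozaki–Hiyama–Kishi cyclisation (CrCl2, NiCl2 cat., DMSO/THF, high dilution) should close C9–C10 with retention of the alkene geometry to the macrocyclic 9-alcohol F5. Silylation (TESOTf, 2,6-lutidine) comes back to the route at 23.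

Step 11 (C8 stereocentre). Felkin facial selectivity in the addition to the α,β-branched aldehyde may be insufficient, because the 1,3-effect of the C6 silyloxy group opposes it, and the C8 epimer then lactonises to the cis-lactone. Enolisation of the aldehyde by the basic nucleophile is a second drain. The fallback replaces kinetic control of C8 by thermodynamic control. It sets out from 17 and takes the cis-rich addition product, the cis-dithianyl lactone F6, through the same MeI/CaCO3 hydrolysis to the cis-lactone aldehyde F7. The C8–H, now α to the formyl group, is then equilibrated with DBU (0.2 equiv, CH2Cl2, 0 °C). This should drain the material to the trans-disposed lactone aldehyde, so the fallback comes back to the route at 22.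

Step 12 (unmasking of C9). The thioacetal next to the electron-withdrawing lactone oxygen may hydrolyse slowly, and prolonged exposure can cost the allylic silyl ether or hydrate and epimerise the α-acyloxy aldehyde. The fallback carries C9 as a protected alcohol and uses no thioacetal. It sets out from 17. Addition of (4-methoxybenzyloxy)methyllithium (from the tributylstannane and n-BuLi, THF, −78 °C) and lactonisation of the alkoxide as in step 11 should give the C9 4-methoxybenzyl ether lactone F8. DDQ (CH2Cl2/pH 7 buffer) gives the 5-(hydroxymethyl) lactone F9, and buffered Dess–Martin oxidation comes back to the route at 22.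

**Further compounds**
F1 | step 13 | tert-butyl (3R,4R,5Z,9E)-4-[(tert-butyldimethylsilyl)oxy]-3-(hydroxymethyl)-10-iodo-6-methylundeca-5,9-dienoate | OC[C@@H](CC(=O)OC(C)(C)C)[C@H](O[Si](C)(C)C(C)(C)C)/C=C(C)\CC/C=C(\C)I
F2 | step 13 | tert-butyl (3S,4R,5Z,9E)-4-[(tert-butyldimethylsilyl)oxy]-3-formyl-10-iodo-6-methylundeca-5,9-dienoate | O=C[C@@H](CC(=O)OC(C)(C)C)[C@H](O[Si](C)(C)C(C)(C)C)/C=C(C)\CC/C=C(\C)I
F3 | step 13 | (4R,5R)-4-{(1R,2Z,6E)-1-[(tert-butyldimethylsilyl)oxy]-7-iodo-3-methylocta-2,6-dien-1-yl}-5-(1,3-dithian-2-yl)oxolan-2-one | S1CCCSC1[C@@H]2OC(=O)C[C@H]2[C@H](O[Si](C)(C)C(C)(C)C)/C=C(C)\CC/C=C(\C)I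
F4 | step 13 | (2R,3R)-3-{(1R,2Z,6E)-1-[(tert-butyldimethylsilyl)oxy]-7-iodo-3-methylocta-2,6-dien-1-yl}-5-oxooxolane-2-carbaldehyde | O=C[C@@H]1OC(=O)C[C@H]1[C@H](O[Si](C)(C)C(C)(C)C)/C=C(C)\CC/C=C(\C)I
F5 | step 13 | (1(10)E,4Z,6R,7R,8R,9S)-6-[(tert-butyldimethylsilyl)oxy]-9-hydroxy-13-norgermacra-1(10),4-dien-12,8-olide | C1C(=O)O[C@@H]2[C@@H]1[C@H](O[Si](C)(C)C(C)(C)C)/C=C(C)\CC/C=C(\C)[C@@H]2O
F6 | step 11 | (4R,5S)-4-{(1R,2Z)-1-[(tert-butyldimethylsilyl)oxy]-3-methyloct-2-en-6-yn-1-yl}-5-(1,3-dithian-2-yl)oxolan-2-one | S1CCCSC1[C@H]2OC(=O)C[C@H]2[C@H](O[Si](C)(C)C(C)(C)C)/C=C(C)\CCC#CC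
F7 | step 11 | (2S,3R)-3-{(1R,2Z)-1-[(tert-butyldimethylsilyl)oxy]-3-methyloct-2-en-6-yn-1-yl}-5-oxooxolane-2-carbaldehyde | O=C[C@H]1OC(=O)C[C@H]1[C@H](O[Si](C)(C)C(C)(C)C)/C=C(C)\CCC#CC
F8 | step 12 | (4R,5R)-4-{(1R,2Z)-1-[(tert-butyldimethylsilyl)oxy]-3-methyloct-2-en-6-yn-1-yl}-5-{[(4-methoxybenzyl)oxy]methyl}oxolan-2-one | COc1ccc(COC[C@@H]2OC(=O)C[C@H]2[C@H](O[Si](C)(C)C(C)(C)C)/C=C(C)\CCC#CC)cc1
F9 | step 12 | (4R,5R)-4-{(1R,2Z)-1-[(tert-butyldimethylsilyl)oxy]-3-methyloct-2-en-6-yn-1-yl}-5-(hydroxymethyl)oxolan-2-one | OC[C@@H]1OC(=O)C[C@H]1[C@H](O[Si](C)(C)C(C)(C)C)/C=C(C)\CCC#CC
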